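In the early readings the solid goes quickly. Elm at 0.333 min shows 30% solid substrate and 41% product, so part of the charge stands unread, presumably dissolved, and birch shows 0% solid at 0.667 min, well before 5.0 min. You can therefore keep the books in partner, counting in fractions of the solid substrate charged.

all flasks: solid substrate 0.46 M

|  | partner | protic impurity | remark | time |
|---|---|---|---|---|
| elm | 1.2 equiv | 4.6 mM | run made earlier |  |
| birch | 1.2 equiv | 6.9 mM | run made earlier |  |
| flask | 1.20 equiv | 9.20 mM |  | 5.0 min |

- elm (time / min: product / %, solid substrate / %): 0.333: 41, 30; 1.00: 79, 0; 1.50: 94, 3; 2.50: 91, 0; 4.00: 96, 0; 5.00: 95, 1; 6.00: 96, 1
- birch (time / min: product / %, solid substrate / %): 0.500: 56, 3; 0.667: 69, 0; 1.00: 81, 0; 1.50: 89, 0; 2.50: 93, 1; 4.00: 94, 0; 6.00: 95, 0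

(readings scatter by 2 percentage points)

- solid substrate is a solid; its amount is given per volume of the solution
- at the start none of the solid substrate is in solution

- dusk: doubling the dissolution coefficient of the solid substrate, all else as stated
- dawn: doubling the amount of partner, all else as stated
- winter: doubling the solubility of the solid substrate, all else as stated

1. the product standing at 5.0 min, as a percentage of the solid substrate charged
2. the change that raises the amount of product at 5.0 min, in percent of the solid substrate charged most ("none" if none brings more than 2 percentage points) (dusk / dawn / winter / none)
3. amount of product at 5.0 min, in percent of the solid substrate charged, after winter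

The opening balance is 1.20 equiv of partner. The first entry is product, one partner each, and elm stands at 96% at 6.00 min. The second entry is protic impurity, which you assume also takes one partner each: at most 1.00% of the charge in elm and 2.00% in the flask. The remainder is lost or left, and the readings can't say which. So carry the waste share, the part of the charged partner that doesn't reach product: 20.0% as read in elm.

Your reckoning holds that share for the flask and charges the extra impurity against product, which gives 95.0%. You hold winter and dusk at that figure too, since birch reads 0% solid substrate by 0.667 min. You choose dawn, because the 5 percentage points still short of full conversion exceeds the 2 points needed.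

The forecast differs: 94%, best none, winter 92.5%, on the ground that “the reaction is finished well before 5 min and rate changes alone gain nothing”.

    solid substrate ⇌ dissolved substrate, rate k1*(cs1 - [dissolved substrate]) while solid is left; crystals form when [dissolved substrate] > cs1 (solubility = 0.360 M, k = 4.00 min⁻¹)
    dissolved substrate + partner → product (k = 11.0 M⁻¹ min⁻¹)
    partner → decomposed reagent (k = 0.200 min⁻¹)
    partner + protic impurity → quenched reagent (k = 10.0 M⁻¹ min⁻¹)

The flask gives 96.6% at 5.0 min, the best change is dawn with a gain of 3.4 points, and winter gives 97.6%. At that time the flask holds 0.0858 M decomposed reagent, which is 18.6% of the solid substrate charged. The waste share of the flask comes to 19.5%. On the neighbour flask with 0.18 M of solid substrate and the same equivalents of partner, the share 20.0% would give 96.0%. That neighbour stands at 88.2%, a waste share of 26.5%, with 0.0421 M decomposed reagent.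

The runs stem from a simulated flask with made-up constants, noise included.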